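The central six-membered ring is read as a vinylogous anhydride: the enol-lactone carbon C5 of the butenolide is doubly bonded to the phenyl-bearing carbon, which carries the ketone attached to benzofuran C2. This O–C=C(Ph)–C(=O) unit is the retron of a condensation between an anhydride carbonyl and a benzyl ketone, and that ketone is the hydrate of a phenylethynyl group. The precursor is thus an isomer of the protected target, a 3-(2-phenylethynylbenzofuran-3-yl)-4-arylmaleic anhydride with both heterocycles in place. Acid and a relay equivalent of water hydrate the alkyne and close the carbocycle onto the anhydride carbonyl in one operation; demethylation finishes.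

Key step: step 5

Remark: the target has no stereocentre and its non-aromatic C=C bonds are fixed inside rings, so no configuration has to be set; 1, 4 and 6 are assumed to be commercial, and the three phenols are carried as methyl ethers.

Step 1
Reactants: 1 4-(bromomethyl)-6,7-dimethoxycoumarin
Product: 2 2-(5,6-dimethoxy-1-benzofuran-3-yl)acetic acid
Conditions: 1 M NaOH (aq), reflux; then HCl to pH 1
Reagents that add atoms: sodium hydroxide, [Na+].[OH-]
Why: Coumarin-to-benzofuran ring contraction of a 4-(halomethyl)coumarin, in which hydroxide opens the lactone, the phenoxide displaces the allylic bromide (5-exo-tet) and the exocyclic double bond shifts into the ring to give the aromatic benzofuran-3-acetate.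

Step 2
Reactants: 2 2-(5,6-dimethoxy-1-benzofuran-3-yl)acetic acid
Product: 3 2-(2-bromo-5,6-dimethoxy-1-benzofuran-3-yl)acetic acid
Conditions: NBS (1.05 equiv), MeCN, 0 °C to rt, dark
Reagents that add atoms: N-bromosuccinimide, O=C1CCC(=O)N1Br
Why: Electrophilic aromatic bromination should go to C2, the most nucleophilic position of a 3-alkylbenzofuran, because the σ-complex is a C3 benzylic cation stabilised by the para 6-methoxy group, while the polar solvent and darkness suppress radical bromination of the CH2 group.

Step 3
Reactants: 3 2-(2-bromo-5,6-dimethoxy-1-benzofuran-3-yl)acetic acid; 4 2-(4-methoxyphenyl)-2-oxoacetic acid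
Product: 5 3-(2-bromo-5,6-dimethoxy-1-benzofuran-3-yl)-4-(4-methoxyphenyl)furan-2,5-dione
Conditions: Ac2O, Et3N, 100 °C
Reagents that add atoms: none
Why: Perkin-type condensation of the arylacetic mixed anhydride with the keto group of the α-keto acid, followed by dehydration and closure of the cis-diacid, is the standard route to unsymmetrical 3,4-diarylmaleic anhydrides, and the 2-bromobenzofuran is inert to Ac2O/Et3N.

Step 4
Reactants: 5 3-(2-bromo-5,6-dimethoxy-1-benzofuran-3-yl)-4-(4-methoxyphenyl)furan-2,5-dione; 6 ethynylbenzene
Product: 7 3-[5,6-dimethoxy-2-(phenylethynyl)-1-benzofuran-3-yl]-4-(4-methoxyphenyl)furan-2,5-dione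
Conditions: PdCl2(PPh3)2 (5 mol %), CuI (5 mol %), Et3N, toluene, 60 °C, anhydrous
Reagents that add atoms: none
Why: Sonogashira coupling at the activated C2–Br bond next to the furan oxygen should proceed, since the fully substituted diarylmaleic anhydride (itself formed in hot Ac2O/Et3N) tolerates a tertiary amine under anhydrous conditions, as halogenated cyclic anhydrides are known to do in this coupling.

Step 5
Reactants: 7 3-[5,6-dimethoxy-2-(phenylethynyl)-1-benzofuran-3-yl]-4-(4-methoxyphenyl)furan-2,5-dione
Product: 10 tri-O-methyl ether of the target, via benzyl ketone 8 (not isolated), via hydroxy lactone 9 (not isolated)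
Conditions: TfOH (0.3 equiv), H2O (1 equiv), PhCl, 80 then 120 °C, sealed tube
Reagents that add atoms: water, O (relay: taken up in 8 and released again from 9; its oxygen can end up in the ring ketone)
Why: Proposed new method: Markovnikov protonation of the alkyne at the phenyl-bearing carbon gives a vinyl cation on the benzofuran side that is trapped by the proximal anhydride carbonyl oxygen (6-exo-dig) and opened by water to benzyl ketone 8, whose enol then adds to the same protonated anhydride carbonyl to give 9, which is dehydrated by the acid to 10, so that water and acid are returned and the step is an isomerisation. The closest known reaction type is the Brønsted acid-catalysed tandem alkyne hydration/aldol condensation of alkynyl ketones (formal endo alkyne–carbonyl metathesis), joined to the known condensation of cyclic anhydride carbonyls with active methylene compounds (Gabriel–Perkin ylidene-lactone synthesis); new is the anhydride carbonyl as acceptor in the tandem, and the water relay is needed because a direct [2+2] oxete path would require a bridgehead alkene. The one ring closed is the six-membered carbocycle, by 6-(enolendo)-exo-trig attack of the enol carbon on the anhydride carbonyl, the five-membered lactone ring being carried over from the anhydride. No stereocentre remains in 10, since the two created in 9 are erased by the dehydration and the new C=C is fixed inside the ring. The step needs hydration with oxygen on the benzofuran-side alkyne carbon, secured by carbonyl participation and by the 6-methoxybenzofuran-2-yl group that stabilises that vinyl cation better than phenyl does, and closure onto the carbonyl next to the benzofuranyl-bearing carbon, secured by the tether because the other carbonyl would give a seven-membered ring.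

Step 6
Reactants: 10 tri-O-methyl ether of the target
Product: 11 target (CNP0139113.0)
Conditions: BBr3 (9 equiv), CH2Cl2, −78 °C to rt; then H2O
Reagents that add atoms: none
Why: Lewis-acid ether cleavage (BBr3 demethylation) by O-coordination and bromide attack on methyl should free the three phenols, while the lactone, the ketone and the quinone methide carry no group that BBr3 cleaves and are released from their boron complexes on aqueous work-up.

Compound list
1 | 4-(bromomethyl)-6,7-dimethoxy-2H-chromen-2-one | COc1cc2OC(=O)C=C(CBr)c2cc1OC | starting material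
2 | 2-(5,6-dimethoxy-1-benzofuran-3-yl)acetic acid | COc1cc2occ(CC(O)=O)c2cc1OC | intermediate
3 | 2-(2-bromo-5,6-dimethoxy-1-benzofuran-3-yl)acetic acid | COc1cc2oc(Br)c(CC(O)=O)c2cc1OC | intermediate
4 | 2-(4-methoxyphenyl)-2-oxoacetic acid | COc1ccc(cc1)C(=O)C(O)=O | starting material
5 | 3-(2-bromo-5,6-dimethoxy-1-benzofuran-3-yl)-4-(4-methoxyphenyl)furan-2,5-dione | COc1ccc(cc1)C1=C(C(=O)OC1=O)c1c(Br)oc2cc(OC)c(OC)cc12 | intermediate
6 | ethynylbenzene (phenylacetylene) | C#Cc1ccccc1 | starting material
7 | 3-[5,6-dimethoxy-2-(phenylethynyl)-1-benzofuran-3-yl]-4-(4-methoxyphenyl)furan-2,5-dione | COc1ccc(cc1)C1=C(C(=O)OC1=O)c1c(C#Cc2ccccc2)oc2cc(OC)c(OC)cc12 | intermediate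
8 | benzyl ketone: 3-[5,6-dimethoxy-2-(phenylacetyl)-1-benzofuran-3-yl]-4-(4-methoxyphenyl)furan-2,5-dione | COc1ccc(cc1)C1=C(C(=O)OC1=O)c1c(C(=O)Cc2ccccc2)oc2cc(OC)c(OC)cc12 | intermediate
9 | hydroxy lactone: aldol adduct of 8, i.e. 10 with water added across the enol-lactone C=C (OH on butenolide C5, H on the phenyl-bearing carbon); the two transient sp3 centres are not controlled and are lost | O=C1OC2(O)C(c3ccccc3)C(=O)c3oc4cc(OC)c(OC)cc4c3C2=C1c1ccc(OC)cc1 | intermediate
10 | tri-O-methyl ether of the target: 11 with OMe in place of the three OH (furo[3,2-a]dibenzofuran-dione core) | O=C1OC2=C(c3ccccc3)C(=O)c3oc4cc(OC)c(OC)cc4c3C2=C1c1ccc(OC)cc1 | intermediate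
11 | target: cyclohexadienone ring fused to the C2–C3 bond of 5,6-dihydroxybenzofuran and to a butenolide; round the six-membered ring from benzofuran C2: C=O, C–Ph, C–O (butenolide C5), butenolide C4 (C=C to butenolide C3 bearing 4-hydroxyphenyl), benzofuran C3 | O=C1OC2=C(c3ccccc3)C(=O)c3oc4cc(O)c(O)cc4c3C2=C1c1ccc(O)cc1 | target

Total step count: 6
Longest linear sequence: 6 steps (1 → 2 → 3 → 5 → 7 → 10 → 11)

Steps most likely to fail

1. Step 5 (Proposed new method). The cascade may stop after the hydration because the enol of the ketone adds too slowly to the weakly electrophilic anhydride carbonyl. The strong acid may also open the anhydride or degrade the alkyne before the ring closes. Fallback with known chemistry: setting out from 7, gold(I)-catalysed hydration (Ph3PAuNTf2 cat., H2O, dioxane, 80 °C) is run with isolation of benzyl ketone 8. A Gabriel–Perkin condensation under basic dehydrating conditions (Ac2O, NaOAc, 120 °C) then closes the ring: the enolate adds to the anhydride carbonyl and the acetylated aldol eliminates. The route is rejoined at 10. This fallback makes no compound outside the compound list (F0).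

2. Step 4. The anhydride ring may be opened by the amine or the copper acetylide, or oxidative addition at the hindered bromide may be so slow that alkyne homocoupling takes over. Fallback: the coupling is moved ahead of anhydride formation. Setting out from 3, Fischer esterification (MeOH, cat. H2SO4, reflux) should give methyl 2-(2-bromo-5,6-dimethoxy-1-benzofuran-3-yl)acetate F1. Sonogashira coupling with 6 should give methyl 2-[5,6-dimethoxy-2-(phenylethynyl)-1-benzofuran-3-yl]acetate F2. Saponification (LiOH, THF/H2O; then HCl) should give 2-[5,6-dimethoxy-2-(phenylethynyl)-1-benzofuran-3-yl]acetic acid F3. Perkin condensation of F3 with 4 (Ac2O, Et3N, 100 °C) comes back to the route at 7.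

3. Step 6. Cleavage of three ethers of different basicity may stay incomplete, or forcing Lewis-acid conditions may degrade the chromophore (bromide addition to the quinone methide, opening of the enol lactone, oxidation of the catechol). Fallback: the protecting group is changed before the sensitive chromophore exists. Setting out from 5, BBr3 (CH2Cl2) should give 3-(2-bromo-5,6-dihydroxy-1-benzofuran-3-yl)-4-(4-hydroxyphenyl)furan-2,5-dione F4, and Ac2O/pyridine its triacetate F5. Sonogashira coupling with 6 should give the alkyne triacetate F6. The acid/water tandem of step 5 should then pass through the benzyl ketone triacetate F7 and the hydroxy lactone triacetate F8 to the triacetate of the target F9. Mild acidic hydrolysis (2 M HCl, dioxane, 50 °C) returns to the route at 11.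

Further compounds
F0 | step 5 | none | none
F1 | step 4 | methyl 2-(2-bromo-5,6-dimethoxy-1-benzofuran-3-yl)acetate | COC(=O)Cc1c(Br)oc2cc(OC)c(OC)cc12
F2 | step 4 | methyl 2-[5,6-dimethoxy-2-(phenylethynyl)-1-benzofuran-3-yl]acetate | COC(=O)Cc1c(C#Cc2ccccc2)oc2cc(OC)c(OC)cc12
F3 | step 4 | 2-[5,6-dimethoxy-2-(phenylethynyl)-1-benzofuran-3-yl]acetic acid | OC(=O)Cc1c(C#Cc2ccccc2)oc2cc(OC)c(OC)cc12
F4 | step 6 | 3-(2-bromo-5,6-dihydroxy-1-benzofuran-3-yl)-4-(4-hydroxyphenyl)furan-2,5-dione | Oc1ccc(cc1)C1=C(C(=O)OC1=O)c1c(Br)oc2cc(O)c(O)cc12
F5 | step 6 | triacetate of F4 | CC(=O)Oc1ccc(cc1)C1=C(C(=O)OC1=O)c1c(Br)oc2cc(OC(C)=O)c(OC(C)=O)cc12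
F6 | step 6 | alkyne triacetate: 7 with OAc in place of the three OMe | CC(=O)Oc1ccc(cc1)C1=C(C(=O)OC1=O)c1c(C#Cc2ccccc2)oc2cc(OC(C)=O)c(OC(C)=O)cc12
F7 | step 6 | benzyl ketone triacetate: 8 with OAc in place of the three OMe | CC(=O)Oc1ccc(cc1)C1=C(C(=O)OC1=O)c1c(C(=O)Cc2ccccc2)oc2cc(OC(C)=O)c(OC(C)=O)cc12
F8 | step 6 | hydroxy lactone triacetate: 9 with OAc in place of the three OMe, transient sp3 centres not controlled | O=C1OC2(O)C(c3ccccc3)C(=O)c3oc4cc(OC(C)=O)c(OC(C)=O)cc4c3C2=C1c1ccc(OC(C)=O)cc1
F9 | step 6 | triacetate of the target 11 | O=C1OC2=C(c3ccccc3)C(=O)c3oc4cc(OC(C)=O)c(OC(C)=O)cc4c3C2=C1c1ccc(OC(C)=O)cc1
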